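**Plan**
- Retrosynthetic cuts, in order: the side-chain ester C–O; the C6–C7 bond of the carbocycle (chromene numbering); the C4a–C5 acyl bond; the O1–C8a bond of the dihydropyranone; the C4–C4a bond; the two C–C bonds at quaternary C8.
- Enabling feature: the carbocycle (C4a, C5, C6, C7, C8, C8a) is an enolised 2-alkylcyclohexane-1,3-dione (C5–OH, C6, C7=O) whose C7 ketone sits next to the non-enolisable quaternary C8. C6–C7 is therefore a Claisen (Dieckmann) bond between a C6 ketone enolate and a C7 ester, in the manner of the polyketide Claisen closure of acylphloroglucinols, and C8 never has to be made by dearomative alkylation.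
- Forward order: cyclobutane unit (from verbenone) → quaternary β-keto ester → dihydropyranone ring → 5-acyl chain → carbocycle (last ring) → free acid.
- Stereochemistry: cyclobutane from (1R,5R)-verbenone; C8 by prenylation of a valine-derived chiral enamine; cis-2,3-dimethyl from an Evans syn-aldol; side-chain centre from cinchona-catalysed desymmetrisation of 3-propylglutaric anhydride.

Key step: step 19

Abbreviation used in names: "Cb-methyl" = [(1S,3R)-2,2-dimethyl-3-(prop-1-en-2-yl)cyclobutyl]methyl; "allyl" = prop-2-en-1-yl.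

Assumption 1: (1R,5R)-(+)-verbenone is taken as purchasable (it is also one allylic oxidation away from (+)-α-pinene).
Assumption 2: the sense of induction in steps 7 and 14 is assigned from the accepted models and has not been checked against a reference; in each case the mirror-image reagent (D-valine ester; the dihydroquinidine-derived catalyst) gives the opposite sense if correlation shows it is needed.

Step 1
Reactants: 1 (1R,5R)-(+)-verbenone
Product: 2 (1R,3S)-3-acetyl-2,2-dimethylcyclobutane-1-carboxylic acid (cis-pinononic acid)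
Conditions: RuCl3·xH2O (cat.), NaIO4, CCl4/MeCN/H2O, rt
Reagents that add atoms: sodium periodate [Na+].[O-]I(=O)(=O)=O; water O
Why: Ruthenium tetroxide cleavage of the enone C=C followed by oxidative decarboxylation of the resulting α-keto acid should leave both ring stereocentres untouched and deliver the cis-1,3-disubstituted cyclobutane.

Step 2
Reactants: 2 cis-pinononic acid
Product: 3 (1R,3R)-2,2-dimethyl-3-(prop-1-en-2-yl)cyclobutane-1-carboxylic acid
Conditions: Ph3PCH3Br, KOtBu (2.5 equiv each), THF, 0 °C→rt; acidic work-up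
Reagents that add atoms: methyltriphenylphosphonium bromide C[P+](c1ccccc1)(c1ccccc1)c1ccccc1.[Br-]
Why: Wittig methylenation of the methyl ketone on the carboxylate salt; any enolisation is expected toward the methyl group, so the cis ring configuration should be kept.

Step 3
Reactants: 3 isopropenyl acid
Product: 4 [(1R,3R)-2,2-dimethyl-3-(prop-1-en-2-yl)cyclobutyl]methanol
Conditions: LiAlH4, Et2O, 0 °C→rt
Reagents that add atoms: none
Why: Hydride reduction of a carboxylic acid to the primary alcohol, with the isolated alkene inert.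

Step 4
Reactants: 4 cyclobutylmethanol
Product: 5 (1R,3R)-1-(iodomethyl)-2,2-dimethyl-3-(prop-1-en-2-yl)cyclobutane
Conditions: I2, PPh3, imidazole, CH2Cl2, 0 °C→rt
Reagents that add atoms: iodine II
Why: Appel-type iodination through the alkoxyphosphonium ion (SN2 at the primary carbon), avoiding the cationic conditions that would ring-expand a cyclobutylcarbinyl system.

Step 5
Reactants: 5 cyclobutylmethyl iodide; 6 allyl acetoacetate
Product: 7 allyl 2-(Cb-methyl)-3-oxobutanoate (mixture of C2 epimers)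
Conditions: NaH, 6 (2 equiv), DMF, 0→60 °C
Reagents that add atoms: none
Why: SN2 C-alkylation of the sodium acetoacetate enolate by a primary iodide (β-branched, hence DMF and heat; excess 6 limits dialkylation); the new C2 centre is erased in step 6.

Step 6
Reactants: 7 alkylated acetoacetate; 8 L-valine tert-butyl ester
Product: 9 allyl (Z)-3-{[(2S)-1-tert-butoxy-3-methyl-1-oxobutan-2-yl]amino}-2-(Cb-methyl)but-2-enoate
Conditions: BF3·OEt2 (cat.), benzene, reflux, Dean–Stark
Reagents that add atoms: none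
Why: Condensation of the ketone with the amine gives the conjugated enamino ester, whose Z geometry is fixed by the N–H···O=C hydrogen bond.

Step 7
Reactants: 9 chiral enamino ester
Product: 12 allyl (2R)-2-acetyl-2-(Cb-methyl)-5-methylhex-4-enoate, via lithium aza-enolate 10 (not isolated), via prenylated ketimine 11 (not isolated)
Conditions: LiN(iPr)2, toluene, −78 °C; HMPA (1 equiv); prenyl bromide, −78→−55 °C; then 1 N HCl, THF, 0 °C→rt
Reagents that add atoms: 1-bromo-3-methylbut-2-ene CC(C)=CCBr; water O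
Why: Chiral-enamine alkylation of an α-alkyl β-keto ester: lithium is held by the enamine N, the enolate O and the valine ester C=O, HMPA fills the open lithium site on the face anti to the isopropyl group, and prenyl bromide attacks C2 from the other face (2R on the model, see assumption 2); mild acid then hydrolyses the ketimine and returns the auxiliary.

Step 8
Reactants: 13 (4S)-4-benzyl-3-propanoyl-1,3-oxazolidin-2-one; 14 acetaldehyde
Product: 16 (4S)-4-benzyl-3-[(2S,3R)-3-hydroxy-2-methylbutanoyl]-1,3-oxazolidin-2-one, via Z dibutylboron enolate 15 (not isolated)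
Conditions: Bu2BOTf, iPr2NEt, CH2Cl2, −78→0 °C; then pH 7 buffer, MeOH, H2O2
Reagents that add atoms: none
Why: Evans syn-aldol through the Z boron enolate and a chair transition state; the benzyl group of the auxiliary controls the face and should give the 2,3-syn (2S,3R) adduct that becomes the cis-2,3-dimethyl unit.

Step 9
Reactants: 16 aldol adduct
Product: 17 (2S,3R)-3-hydroxy-N-methoxy-N,2-dimethylbutanamide
Conditions: MeNH(OMe)·HCl, AlMe3, CH2Cl2, −15→0 °C
Reagents that add atoms: N,O-dimethylhydroxylamine hydrochloride CNOC.Cl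
Why: Aluminium-amide transamidation of the exocyclic imide carbonyl, assisted by the free β-hydroxyl, releases the auxiliary without touching the α-centre.

Step 10
Reactants: 17 hydroxy Weinreb amide
Product: 18 (2S,3R)-3-[(tert-butyldimethylsilyl)oxy]-N-methoxy-N,2-dimethylbutanamide
Conditions: TBSCl, imidazole, DMF, rt
Reagents that add atoms: tert-butyldimethylsilyl chloride CC(C)(C)[Si](C)(C)Cl
Why: Standard silylation of the secondary alcohol blocks retro-aldol and O-acylation in the next step.

Step 11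
Reactants: 12 quaternary β-keto ester; 18 silylated Weinreb amide
Product: 20 allyl (2R)-2-[(4S,5R)-5-{[tert-butyl(dimethyl)silyl]oxy}-4-methyl-3-oxohexanoyl]-2-(Cb-methyl)-5-methylhex-4-enoate, via lithium enolate 19 (not isolated)
Conditions: LiN(iPr)2 (1.1 equiv), THF, −78 °C; then 18, −78→0 °C; aq. NH4Cl
Reagents that add atoms: none
Why: The methyl group is the only enolisable position of 12 (C2 is quaternary); its lithium enolate acylates on carbon with the Weinreb amide, and the chelated tetrahedral intermediate should prevent over-addition and epimerisation of the α-methyl centre.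

Step 12
Reactants: 20 silyloxy β-diketone
Product: 22 allyl (2R)-2-[(2R,3S)-2,3-dimethyl-4-oxo-3,4-dihydro-2H-pyran-6-yl]-2-(Cb-methyl)-5-methylhex-4-enoate, via hydroxy diketone 21 (not isolated)
Conditions: HF·pyridine, THF, 0 °C→rt; then TsOH·H2O (cat.), CH2Cl2, 4 Å sieves, rt
Reagents that add atoms: none
Why: Desilylation then acid-catalysed cyclodehydration of the δ-hydroxy-β-diketone (hemiketal, loss of water); only the carbonyl next to the quaternary carbon is 1,5 to the hydroxyl, so the ring oxygen ends on that carbon and both methyl-bearing centres are retained (cis).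

Step 13
Reactants: 22 dihydropyranone
Product: 23 allyl (2R)-2-[(2R,3S)-5-iodo-2,3-dimethyl-4-oxo-3,4-dihydro-2H-pyran-6-yl]-2-(Cb-methyl)-5-methylhex-4-enoate
Conditions: I2, pyridine, CH2Cl2, 0 °C→rt, dark; aq. Na2S2O3
Reagents that add atoms: iodine II
Why: Electrophilic α-iodination of a β-alkoxy enone (push–pull alkene); substitution at C5 becomes irreversible when pyridine removes the proton, whereas iodine adds only reversibly to the isolated alkenes.

Step 14
Reactants: 24 3-propylglutaric anhydride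
Product: 25 (3R)-3-(2-methoxy-2-oxoethyl)hexanoic acid
Conditions: (DHQ)2AQN (10 mol %), MeOH, Et2O, −40 °C
Reagents that add atoms: methanol CO
Why: Cinchona-alkaloid-catalysed methanolysis that selects one of the two enantiotopic carbonyls of the prochiral anhydride (general-base catalysis by the quinuclidine nitrogen) sets the side-chain stereocentre (see assumption 2).

Step 15
Reactants: 25 hemiester
Product: 26 methyl (3R)-3-(2-hydroxyethyl)hexanoate
Conditions: BH3·SMe2, THF, −10→0 °C; MeOH quench; used at once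
Reagents that add atoms: none
Why: Borane reduces the free carboxylic acid much faster than the methyl ester; prompt use avoids lactonisation of the 5-hydroxy ester.

Step 16
Reactants: 26 hydroxy ester
Product: 27 methyl (3R)-3-(2-oxoethyl)hexanoate
Conditions: Dess–Martin periodinane, NaHCO3, CH2Cl2, 0 °C→rt
Reagents that add atoms: none
Why: Mild buffered oxidation of the primary alcohol to the aldehyde; the stereocentre is β to the new carbonyl and cannot epimerise.

Step 17
Reactants: 23 iodopyranone; 27 aldehyde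
Product: 29 methyl (3R)-5-hydroxy-5-{(2R,3S)-6-[(2R)-2-(Cb-methyl)-5-methyl-1-oxo-1-(allyloxy)hex-4-en-2-yl]-2,3-dimethyl-4-oxo-3,4-dihydro-2H-pyran-5-yl}-3-propylpentanoate (carbinol epimers), via pyranonylmagnesium chloride 28 (not isolated)
Conditions: iPrMgCl·LiCl (1.1 equiv), THF, −40 °C; then 27, −40→−20 °C; aq. NH4Cl
Reagents that add atoms: none
Why: Iodine–magnesium exchange on the α-iodo enone gives a carbonyl-chelated alkenylmagnesium that is kept cold to suppress β-alkoxide elimination and adds 1,2 to the aldehyde, far more electrophilic than either ester; the carbinol centre is oxidised next.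

Step 18
Reactants: 29 allylic alcohol
Product: 30 methyl (3R)-5-{(2R,3S)-6-[(2R)-2-(Cb-methyl)-5-methyl-1-oxo-1-(allyloxy)hex-4-en-2-yl]-2,3-dimethyl-4-oxo-3,4-dihydro-2H-pyran-5-yl}-5-oxo-3-propylpentanoate
Conditions: Dess–Martin periodinane, NaHCO3, CH2Cl2, 0 °C→rt
Reagents that add atoms: none
Why: Neutral oxidation of the secondary allylic alcohol to the 5-acyl dihydropyranone, with no base that could epimerise the cis-dimethyl centre.

Step 19
Reactants: 30 keto diester
Product: 32 methyl (3S)-3-[(2R,3S,8R)-8-(Cb-methyl)-5-hydroxy-2,3-dimethyl-8-(3-methylbut-2-en-1-yl)-4,7-dioxo-3,4,7,8-tetrahydro-2H-chromen-6-yl]hexanoate, via lithium enolate 31 (not isolated)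
Conditions: LiN(SiMe3)2 (1.2 equiv), THF, −78→0 °C; then cold 0.5 N HCl
Reagents that add atoms: none
Why: The base removes a proton of the CH2 between the C5 ketone and the side-chain stereocentre (the ester-bearing carbon is quaternary, so the allyl ester can act only as acceptor), the enolate carbon attacks the ester carbonyl, allyloxide leaves and the resulting β-triketone (a vinylogous acid) is deprotonated at once, which makes the closure irreversible. The closest known reaction type is the Dieckmann/Claisen cyclisation of δ-keto esters to cyclohexane-1,3-diones, the laboratory counterpart of the polyketide Claisen closure that gives acylphloroglucinols. The six-membered carbocycle closes in the 6-(enolendo)-exo-trig mode, helped by the gem-dialkyl effect of the quaternary carbon and by the cis arrangement of the two reacting arms on the pyranone C5=C6 bond. No stereocentre is created; the existing ones should survive because the quaternary carbon cannot enolise, the side-chain centre is β to the enolate, and the cis-dimethyl CH is deprotonated more slowly than the CH2 and is shielded in the anionic product. The selectivity needed is C- over O-acylation and this CH2 over the ester CH2 and the ring CH(Me): the first is secured thermodynamically (any enol lactone is reopened by allyloxide and funnelled to the triketonate), the second by acidity and access.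

Step 20
Reactants: 32 methyl ester
Product: 33 (3S)-3-[(2R,3S,8R)-8-(Cb-methyl)-5-hydroxy-2,3-dimethyl-8-(3-methylbut-2-en-1-yl)-4,7-dioxo-3,4,7,8-tetrahydro-2H-chromen-6-yl]hexanoic acid (target)
Conditions: Me3SnOH, 1,2-dichloroethane, 70 °C; then 5% aq. KHSO4
Reagents that add atoms: trimethyltin hydroxide C[Sn](C)(C)O
Why: Near-neutral tin-hydroxide cleavage of the unhindered methyl ester avoids both the strong acid that would cyclise the prenyl group or open the cyclobutylcarbinyl system and the strong base that would epimerise the cis-dimethylpyranone.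

**Compound list**
1 | (1R,5R)-(+)-verbenone | CC1=CC(=O)[C@@H]2C[C@H]1C2(C)C | starting material
2 | (1R,3S)-3-acetyl-2,2-dimethylcyclobutane-1-carboxylic acid | CC(=O)[C@H]1C[C@@H](C(=O)O)C1(C)C | intermediate
3 | (1R,3R)-2,2-dimethyl-3-(prop-1-en-2-yl)cyclobutane-1-carboxylic acid | C=C(C)[C@H]1C[C@@H](C(=O)O)C1(C)C | intermediate
4 | [(1R,3R)-2,2-dimethyl-3-(prop-1-en-2-yl)cyclobutyl]methanol | C=C(C)[C@H]1C[C@@H](CO)C1(C)C | intermediate
5 | (1R,3R)-1-(iodomethyl)-2,2-dimethyl-3-(prop-1-en-2-yl)cyclobutane | C=C(C)[C@H]1C[C@@H](CI)C1(C)C | intermediate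
6 | allyl acetoacetate | CC(=O)CC(=O)OCC=C | starting material
7 | allyl 2-(Cb-methyl)-3-oxobutanoate (C2 epimers) | C=C(C)[C@H]1C[C@@H](CC(C(C)=O)C(=O)OCC=C)C1(C)C | intermediate
8 | L-valine tert-butyl ester | CC(C)[C@H](N)C(=O)OC(C)(C)C | starting material
9 | allyl (Z)-3-{[(2S)-1-tert-butoxy-3-methyl-1-oxobutan-2-yl]amino}-2-(Cb-methyl)but-2-enoate | C=CCOC(=O)/C(C[C@@H]1C[C@H](C(C)=C)C1(C)C)=C(/C)N[C@@H](C(C)C)C(=O)OC(C)(C)C | intermediate
10 | N-lithio aza-enolate of 9 | C=CCOC(=O)/C(C[C@@H]1C[C@H](C(C)=C)C1(C)C)=C(/C)N([Li])[C@@H](C(C)C)C(=O)OC(C)(C)C | intermediate (not isolated)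
11 | allyl (2R)-2-[1-{[(2S)-1-tert-butoxy-3-methyl-1-oxobutan-2-yl]imino}ethyl]-2-(Cb-methyl)-5-methylhex-4-enoate | C=C(C)[C@H]1C[C@@H](C[C@](CC=C(C)C)(C(C)=N[C@@H](C(C)C)C(=O)OC(C)(C)C)C(=O)OCC=C)C1(C)C | intermediate (not isolated)
12 | allyl (2R)-2-acetyl-2-(Cb-methyl)-5-methylhex-4-enoate | C=C(C)[C@H]1C[C@@H](C[C@](CC=C(C)C)(C(C)=O)C(=O)OCC=C)C1(C)C | intermediate
13 | (4S)-4-benzyl-3-propanoyl-1,3-oxazolidin-2-one | CCC(=O)N1[C@@H](Cc2ccccc2)COC1=O | starting material
14 | acetaldehyde | CC=O | starting material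
15 | Z dibutylboron enolate of 13 | C/C=C(\OB(CCCC)CCCC)N1[C@@H](Cc2ccccc2)COC1=O | intermediate (not isolated)
16 | (4S)-4-benzyl-3-[(2S,3R)-3-hydroxy-2-methylbutanoyl]-1,3-oxazolidin-2-one | C[C@@H](O)[C@H](C)C(=O)N1[C@@H](Cc2ccccc2)COC1=O | intermediate
17 | (2S,3R)-3-hydroxy-N-methoxy-N,2-dimethylbutanamide | C[C@@H](O)[C@H](C)C(=O)N(C)OC | intermediate
18 | (2S,3R)-3-[(tert-butyldimethylsilyl)oxy]-N-methoxy-N,2-dimethylbutanamide | C[C@@H](O[Si](C)(C)C(C)(C)C)[C@H](C)C(=O)N(C)OC | intermediate
19 | lithium enolate of 12 (methyl ketone side) | C=C(C)[C@H]1C[C@@H](C[C@](CC=C(C)C)(C(=C)O[Li])C(=O)OCC=C)C1(C)C | intermediate (not isolated)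
20 | allyl (2R)-2-[(4S,5R)-5-{[tert-butyl(dimethyl)silyl]oxy}-4-methyl-3-oxohexanoyl]-2-(Cb-methyl)-5-methylhex-4-enoate | C=C(C)[C@H]1C[C@@H](C[C@](CC=C(C)C)(C(=O)CC(=O)[C@@H](C)[C@@H](C)O[Si](C)(C)C(C)(C)C)C(=O)OCC=C)C1(C)C | intermediate
21 | allyl (2R)-2-[(4S,5R)-5-hydroxy-4-methyl-3-oxohexanoyl]-2-(Cb-methyl)-5-methylhex-4-enoate (with its cyclic hemiketal) | C=C(C)[C@H]1C[C@@H](C[C@](CC=C(C)C)(C(=O)CC(=O)[C@@H](C)[C@@H](C)O)C(=O)OCC=C)C1(C)C | intermediate (not isolated)
22 | allyl (2R)-2-[(2R,3S)-2,3-dimethyl-4-oxo-3,4-dihydro-2H-pyran-6-yl]-2-(Cb-methyl)-5-methylhex-4-enoate | C=C(C)[C@H]1C[C@@H](C[C@@](CC=C(C)C)(C(=O)OCC=C)C2=CC(=O)[C@@H](C)[C@@H](C)O2)C1(C)C | intermediate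
23 | allyl (2R)-2-[(2R,3S)-5-iodo-2,3-dimethyl-4-oxo-3,4-dihydro-2H-pyran-6-yl]-2-(Cb-methyl)-5-methylhex-4-enoate | C=C(C)[C@H]1C[C@@H](C[C@@](CC=C(C)C)(C(=O)OCC=C)C2=C(I)C(=O)[C@@H](C)[C@@H](C)O2)C1(C)C | intermediate
24 | 3-propylglutaric anhydride (4-propyloxane-2,6-dione) | CCCC1CC(=O)OC(=O)C1 | starting material
25 | (3R)-3-(2-methoxy-2-oxoethyl)hexanoic acid | CCC[C@H](CC(=O)O)CC(=O)OC | intermediate
26 | methyl (3R)-3-(2-hydroxyethyl)hexanoate | CCC[C@H](CCO)CC(=O)OC | intermediate
27 | methyl (3R)-3-(2-oxoethyl)hexanoate | CCC[C@H](CC=O)CC(=O)OC | intermediate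
28 | C5 chloromagnesio derivative of 23 | C=C(C)[C@H]1C[C@@H](C[C@@](CC=C(C)C)(C(=O)OCC=C)C2=C([Mg]Cl)C(=O)[C@@H](C)[C@@H](C)O2)C1(C)C | intermediate (not isolated)
29 | methyl (3R)-5-hydroxy-5-{(2R,3S)-6-[(2R)-2-(Cb-methyl)-5-methyl-1-oxo-1-(allyloxy)hex-4-en-2-yl]-2,3-dimethyl-4-oxo-3,4-dihydro-2H-pyran-5-yl}-3-propylpentanoate (carbinol epimers) | C=C(C)[C@H]1C[C@@H](C[C@@](CC=C(C)C)(C(=O)OCC=C)C2=C(C(O)C[C@@H](CCC)CC(=O)OC)C(=O)[C@@H](C)[C@@H](C)O2)C1(C)C | intermediate
30 | methyl (3R)-5-{(2R,3S)-6-[(2R)-2-(Cb-methyl)-5-methyl-1-oxo-1-(allyloxy)hex-4-en-2-yl]-2,3-dimethyl-4-oxo-3,4-dihydro-2H-pyran-5-yl}-5-oxo-3-propylpentanoate | C=C(C)[C@H]1C[C@@H](C[C@@](CC=C(C)C)(C(=O)OCC=C)C2=C(C(=O)C[C@@H](CCC)CC(=O)OC)C(=O)[C@@H](C)[C@@H](C)O2)C1(C)C | intermediate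
31 | lithium enolate of 30 (ketone CH2 side) | C=C(C)[C@H]1C[C@@H](C[C@@](CC=C(C)C)(C(=O)OCC=C)C2=C(C(O[Li])=C[C@@H](CCC)CC(=O)OC)C(=O)[C@@H](C)[C@@H](C)O2)C1(C)C | intermediate (not isolated)
32 | methyl (3S)-3-[(2R,3S,8R)-8-(Cb-methyl)-5-hydroxy-2,3-dimethyl-8-(3-methylbut-2-en-1-yl)-4,7-dioxo-3,4,7,8-tetrahydro-2H-chromen-6-yl]hexanoate | C=C(C)[C@H]1C[C@@H](C[C@@]2(CC=C(C)C)C(=O)C([C@@H](CCC)CC(=O)OC)=C(O)C3=C2O[C@H](C)[C@H](C)C3=O)C1(C)C | intermediate
33 | (3S)-3-[(2R,3S,8R)-8-(Cb-methyl)-5-hydroxy-2,3-dimethyl-8-(3-methylbut-2-en-1-yl)-4,7-dioxo-3,4,7,8-tetrahydro-2H-chromen-6-yl]hexanoic acid | C=C(C)[C@H]1C[C@@H](C[C@@]2(CC=C(C)C)C(=O)C([C@@H](CCC)CC(=O)O)=C(O)C3=C2O[C@H](C)[C@H](C)C3=O)C1(C)C | target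

**Count**
Total steps: 20. Longest linear sequence: 14 steps (1–7, 11–13, 17–20).

**Steps most likely to fail and fallbacks**

Step 19 (ring closure). The risk is that C–C bond formation at the neopentyl-type ester is outrun by O-acylation to an enol lactone that does not funnel onward, or by enolisation at the ring CH(Me) with loss of the cis configuration. The fallback upgrades the acceptor and makes enolisation soft. It sets out from 30: Pd(PPh3)4 (zerovalent palladium, catalytic) with morpholine in THF removes the allyl group to give (2R)-2-{(2R,3S)-5-[(3R)-5-methoxy-5-oxo-3-propylpentanoyl]-2,3-dimethyl-4-oxo-3,4-dihydro-2H-pyran-6-yl}-2-(Cb-methyl)-5-methylhex-4-enoic acid F1. 1-Chloro-N,N,2-trimethylprop-1-en-1-amine in CH2Cl2 at 0 °C converts it under neutral conditions into the corresponding acid chloride F2. MgBr2·OEt2 and iPr2NEt in CH2Cl2 then enolise the ketone as its magnesium chelate, and intramolecular C-acylation of ketones by acid chlorides under such soft enolisation should return to 32.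

Step 13 (iodination). The risk is iodonium formation at the prenyl or isopropenyl alkene followed by iodocyclisation onto the ester or enone oxygen, competing with substitution at C5. The fallback attaches the acyl chain before the ring double bond exists and needs no halogen. It sets out from 20: HF·pyridine in THF, then PPTS, MeOH and HC(OMe)3 give allyl (2R)-2-[(5S,6R)-2-methoxy-5,6-dimethyl-4-oxooxan-2-yl]-2-(Cb-methyl)-5-methylhex-4-enoate F4, the methyl ketal of the hemiketal form. Kinetic deprotonation at the ring CH2 with LiN(iPr)2 at −78 °C and aldol addition to 27 gives the β-hydroxy ketone F5. Dess–Martin periodinane gives the β-diketone F6, and TsOH in CH2Cl2 eliminates methanol across the ketal carbon and the doubly activated CH to return to 30.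

Step 7 (quaternary centre). The risk is poor or reversed facial selectivity in the enamine alkylation, or SN2′ attack of the prenyl bromide. Because the cyclobutane is already enantiopure, the two C2 configurations are diastereomers, so the fallback replaces induction by separation. It sets out from 7: NaH and prenyl bromide in THF give 12 together with allyl (2S)-2-acetyl-2-(Cb-methyl)-5-methylhex-4-enoate F3. The two are separated by preparative HPLC (if needed after carrying the pair through steps 11 and 12, where the pyranone centres lie closer), and the route is rejoined at 12.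

Further compounds
F1 | step 19 | (2R)-2-{(2R,3S)-5-[(3R)-5-methoxy-5-oxo-3-propylpentanoyl]-2,3-dimethyl-4-oxo-3,4-dihydro-2H-pyran-6-yl}-2-(Cb-methyl)-5-methylhex-4-enoic acid | C=C(C)[C@H]1C[C@@H](C[C@@](CC=C(C)C)(C(=O)O)C2=C(C(=O)C[C@@H](CCC)CC(=O)OC)C(=O)[C@@H](C)[C@@H](C)O2)C1(C)C
F2 | step 19 | (2R)-2-{(2R,3S)-5-[(3R)-5-methoxy-5-oxo-3-propylpentanoyl]-2,3-dimethyl-4-oxo-3,4-dihydro-2H-pyran-6-yl}-2-(Cb-methyl)-5-methylhex-4-enoyl chloride | C=C(C)[C@H]1C[C@@H](C[C@@](CC=C(C)C)(C(=O)Cl)C2=C(C(=O)C[C@@H](CCC)CC(=O)OC)C(=O)[C@@H](C)[C@@H](C)O2)C1(C)C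
F3 | step 7 | allyl (2S)-2-acetyl-2-(Cb-methyl)-5-methylhex-4-enoate | C=C(C)[C@H]1C[C@@H](C[C@@](CC=C(C)C)(C(C)=O)C(=O)OCC=C)C1(C)C
F4 | step 13 | allyl (2R)-2-[(5S,6R)-2-methoxy-5,6-dimethyl-4-oxooxan-2-yl]-2-(Cb-methyl)-5-methylhex-4-enoate (ketal epimers) | C=C(C)[C@H]1C[C@@H](C[C@@](CC=C(C)C)(C(=O)OCC=C)C2(OC)CC(=O)[C@@H](C)[C@@H](C)O2)C1(C)C
F5 | step 13 | methyl (3R)-5-hydroxy-5-{(5S,6R)-2-methoxy-2-[(2R)-2-(Cb-methyl)-5-methyl-1-oxo-1-(allyloxy)hex-4-en-2-yl]-5,6-dimethyl-4-oxooxan-3-yl}-3-propylpentanoate (epimer mixture) | C=C(C)[C@H]1C[C@@H](C[C@@](CC=C(C)C)(C(=O)OCC=C)C2(OC)C(C(O)C[C@@H](CCC)CC(=O)OC)C(=O)[C@@H](C)[C@@H](C)O2)C1(C)C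
F6 | step 13 | methyl (3R)-5-{(5S,6R)-2-methoxy-2-[(2R)-2-(Cb-methyl)-5-methyl-1-oxo-1-(allyloxy)hex-4-en-2-yl]-5,6-dimethyl-4-oxooxan-3-yl}-5-oxo-3-propylpentanoate (epimer mixture) | C=C(C)[C@H]1C[C@@H](C[C@@](CC=C(C)C)(C(=O)OCC=C)C2(OC)C(C(=O)C[C@@H](CCC)CC(=O)OC)C(=O)[C@@H](C)[C@@H](C)O2)C1(C)C
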